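## Structural features

The target 11 is 3,4,6-tribromo-5-methylbenzene-1,2-diol: one benzene ring with no ring hydrogen, hydroxyl groups on the neighbouring carbons C1 and C2, bromine on C3, C4 and C6, and a methyl group on C5 between the bromines of C4 and C6. There is no second ring, no chain beyond the methyl group and no stereocentre, so nothing has to be controlled in space. The sensitive part is the electron-rich catechol, which is oxidised to the o-quinone by air once it is ionised and by surplus electrophilic halogen; the three aryl C–Br bonds in turn rule out reductive conditions late in the route. Since every ring carbon that bears neither oxygen nor methyl carries bromine, placing the halogens is less of a problem than it looks; what must be right is the relation of the methyl group to the two oxygens (para to the C2 oxygen, meta to the C1 oxygen) and the introduction of three bromines without oxidising the diol. For a synthesis that builds the ring, the question is which open-chain pieces deliver two adjacent oxygenated carbons and the methyl branch in that relation. The key step uses the fact that C1 and C2 with their oxygens are the two carbonyl carbons of an oxalyl unit, bonded on either side to C6 and C3, and that C6–C5(CH3)–C4–C3 is the four-carbon chain between the two carboxyl groups of a 3-methyladipate. The carboxyl carbons of that diester then sit on C6 and C3, each next to a hydroxyl, where two of the bromines are wanted and where a carboxyl group can be exchanged for bromine.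

## Logic of the disconnections

11 to 8. The three C–Br bonds are cut: C3–Br and C6–Br are traced back to C–CO2H, and C4–Br to C–H. A carboxyl group ortho to a phenolic hydroxyl is a latent bromine, because electrophilic attack at the carboxyl-bearing carbon is followed by decarboxylation. The gain is that 8 carries no halogen, so no earlier step has to tolerate C–Br and all three bromines arrive in one operation. The demand on the forward step is a threefold bromination of a free catechol without oxidation, which calls for measured halogen, an acidic medium and a reducing work-up.

8 to 7. The two carboxyl O–H bonds are replaced by O–ethyl bonds. The ring synthesis needs ester groups on C3 and C6 to make the adjacent CH2 groups enolisable, whereas the halogen exchange needs the free acids. The forward step is a hydrolysis in which the C6 ester is shielded by the C1 hydroxyl and the C5 methyl group, and in which the catechol is ionised, so oxygen must be excluded.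

7 to 5. The aromatic ring is taken back by adding one hydrogen each to C4 and C5. This uncovers a cyclic 1,2-diketone (as its bis-enol) flanked by two ester-bearing carbons, that is, two β-keto ester units sharing the C1–C2 bond. The forward step must remove exactly two hydrogens; a stray substitution at C4 would be tolerable because that carbon is brominated later anyway.

5 to 2 and 3. The bonds C6–C1 and C2–C3 are cut, each being the bond between an ester α-carbon and a ketone carbon. This is the strategic cut: the ring and both C–O bonds come from two open-chain diesters in one operation, and the methyl group falls on C5 by virtue of the branch in 2. The demand is a crossed condensation that must beat the five-ring self-condensation of 2 and must proceed at both α-carbons. The design answers this with ethyl esters on both partners matched to the ethoxide base, so that ester exchange is degenerate, with 3 held close to one equivalent so that two separate molecules of 3 are not attached to one molecule of 2, and with 2 added last and slowly to 3 and base. Racemic 2 suffices, because its stereocentre becomes an aromatic carbon.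

2 to 1. The two ester C–O bonds are cut to give the commercial diacid 1. The forward step only has to be complete and to give a dry diester.

## Other disconnections considered

Alternative 1: The cut removes the C5–CH3 and C6–Br bonds together and leads back to an aryne.
- Forward key step: the ring CH of 4-bromo-1,2-dimethoxybenzene A1 that lies between Br and OMe is metalated with lithium 2,2,6,6-tetramethylpiperidide, and elimination of LiBr from the aryllithium generates 3,4-dimethoxybenzyne A2. MeMgBr then delivers its methyl group to the carbon of A2 that is farther from OMe, and the aryl–magnesium bond left next to OMe is brominated with BrCCl2CCl2Br, so that the product is 3-bromo-1,2-dimethoxy-4-methylbenzene A3. Bromination of the two ring CH positions that A3 still has would give 1,2,4-tribromo-5,6-dimethoxy-3-methylbenzene A4, and BBr3 would cleave both ethers of A4 to free the catechol.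
- In its favour: the ring is bought, and the target is three steps from A1 against five in the chosen plan. On step count Alternative 1 is the better. The methyl ethers of A3 and A4 also shield the catechol from oxidation during bromination, a second real advantage.
- Against it: the amide base, the Grignard reagent and the newly formed aryl-metal all compete for A2. Deprotonation of A1 on the other side of bromine would give the isomeric aryne and constitutional isomers of A3. The sequence needs cryogenic organometallic work and ends with a double demethylation of the hexasubstituted arene A4.
- Comparison: the methyl/bromine relation that A3 sets with care does not need setting here, since all free positions take bromine in the end, so on positional outcome it is the equal of the chosen plan, not better. Mechanistically it relies on polar aryne chemistry, whereas the chosen plan uses carbonyl condensations at ordinary temperatures with no protecting group.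

Alternative 2: The cut takes out C6 with its bromine as a one-carbon unit (bonds C6–C1 and C6–C5), contracting the benzene ring to a cyclopentadiene.
- Forward key step: cyclotene A5 would be O-methylated to 2-methoxy-3-methylcyclopent-2-en-1-one A6, and the enolate of A6 would be converted into its enol ester, 5-methoxy-4-methylcyclopenta-1,4-dien-1-yl pivalate A7. CBr2, generated from CHBr3 with KOt-Bu, is expected to cyclopropanate the double bond of A7 that carries OMe and CH3. Ionisation of one C–Br bond with opening of the three-membered ring, then loss of a proton, enlarges the ring to 3-bromo-2-methoxy-4-methylphenyl pivalate A8, whose bromine sits on the inserted carbon C6.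
- In its favour: A5 is cheap and already holds the methyl group and both oxygens in the right relation, and one bromine is placed by construction.
- Against it: A7 has two electron-rich double bonds. Addition to the enol pivalate double bond would, after ring opening, give an arene with the methyl group next to an oxygen-bearing carbon, which is a different carbon skeleton and not just a different halogen pattern. A7 is also prone to 1,5-hydrogen shifts and Diels–Alder dimerisation, and KOt-Bu can cleave the enol ester.
- Comparison: two brominations and two deprotections follow A8, about six steps in all from A5, so it is slightly longer than the chosen plan. It is the equal of the chosen plan in building the benzene ring and better at telling the two oxygens apart, which is of no use for a target with two free hydroxyls. It is weaker in site selectivity.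

Alternative 3: The cut is C1–C2, the bond between the two oxygenated carbons.
- Forward key step: racemic dimethyl 3-methyladipate A9 is reduced with Na in hot toluene in the presence of Me3SiCl; the acyloin coupling joins the two ester carbons, and the enediolate is trapped as racemic 4-methyl-1,2-bis(trimethylsilyloxy)cyclohex-1-ene A10. A10 must then be raised by two oxidation levels, to the α-diketone and on to the arene 4-methylbenzene-1,2-diol A11, before three brominations.
- In its favour: it uses the same cheap seven-carbon chain as the chosen plan, and every carbon of A9 ends in the target. The chosen plan expels both carboxyl carbons of 2 as CO2 and brings in two others from 3, so Alternative 3 is better in atom economy. Silyl trapping removes alkoxide, so the five-ring self-condensation that the chosen key step must outrun is absent; on that point it is also better. The step count is equal to the chosen plan or one lower.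
- Against it: hot Na dispersion is the more hazardous operation, and A10 is moisture-sensitive. Aromatising an unactivated diketone lacks the ester-activated enols that should make step 3 of the chosen plan mild.
- Comparison: A11 is a catalogue compound, so this ring synthesis only reproduces a purchasable arene. The same remark applies in part to the chosen plan. Its ring construction is justified by the positional certainty that the carboxyl groups give to the C3 and C6 bromines and by crystalline intermediates (5, 7, 8), not by necessity.

Key step: step 2

Remark on the chemistry: 5 is written as its bis-enol; its keto–enol tautomers interconvert and are expected to behave alike in step 3.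

Step 1
Reactants: 1 racemic 3-methyladipic acid (3-methylhexanedioic acid)
Product: 2 racemic diethyl 3-methyladipate
Conditions: EtOH (solvent), H2SO4 (cat.), reflux
Reagents that add atoms: ethanol, CCO
Why: Fischer esterification driven by the excess of ethanol; ethyl esters are chosen so that ethoxide in step 2 can only exchange like for like. The stereocentre is not touched and is of no consequence, since it becomes an aromatic carbon in step 3.

Step 2
Reactants: 2 racemic diethyl 3-methyladipate; 3 diethyl oxalate
Product: 5 racemic diethyl 2,3-dihydroxy-5-methylcyclohexa-1,3-diene-1,4-dicarboxylate (bis-enol of the 2,3-dioxo diester), via mono-oxalyl adipate 4 (not isolated)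
Conditions: NaOEt (2.2 equiv), 3 (1.1 equiv), Et2O–EtOH, 0 °C; 2 added slowly; rt, then reflux; then cold aq HCl
Reagents that add atoms: none
Why: Crossed Claisen condensation followed by a Dieckmann-type closure, the reaction type by which adipate and glutarate esters are annulated with oxalate esters to cyclic 1,2-diones. An α-CH2 of 2 is deprotonated by ethoxide (the one remote from the methyl branch should react first) and the ester enolate adds to 3, which cannot enolise and is the most electrophilic ester present; expulsion of ethoxide gives 4 as its stabilised enolate. Deprotonation of the second α-CH2 and attack on the remaining oxalyl ester carbonyl then close the carbocycle in a 6-(enolexo)-exo-trig mode, which completes the two new bonds (C6–C1 and C2–C3 in target numbering). Both new 1,3-dicarbonyl units are deprotonated by the second equivalent of base, and the sparingly soluble disodium salt of 5 should act as the thermodynamic sink that pulls the reversible Claisen equilibria forward; acidification liberates 5. No stereocentre is created: the two ester-bearing carbons end as enol sp2 centres, and the methyl-bearing carbon is carried as the racemate until it is flattened in step 3. The selectivity needed is chemoselectivity for the crossed condensation over self-closure of 2 to a cyclopentanone β-keto ester; it is secured by having 3 and NaOEt in the flask before 2 is added slowly, so that each enolate of 2 meets a local excess of the better electrophile, and by the expected reversibility of any five-ring β-keto ester under ethoxide. Regiochemistry is not an issue, because both α-carbons must be acylated and either order leads to 5, and 3 is kept near one equivalent so that attachment of two separate oxalyl units, which would block ring closure, is not favoured.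

Step 3
Reactants: 5 racemic diethyl 2,3-dihydroxy-5-methylcyclohexa-1,3-diene-1,4-dicarboxylate
Product: 7 diethyl 2,3-dihydroxy-5-methylterephthalate, via α-bromo keto-enol diester 6 (not isolated)
Conditions: Br2 (1.0 equiv), AcOH, 15 °C, then 60 °C
Reagents that add atoms: none
Why: Halogenation–dehydrohalogenation aromatisation of a cyclic bis-enol: Br2 attacks an ester-bearing enol carbon to give 6, loss of HBr towards the neighbouring ring CH2 gives a dienone, and enolisation through the methyl-bearing CH delivers the aromatic catechol 7. The two ester groups deactivate the new arene, and a stray bromination at its one free ring CH would be harmless, since that carbon is brominated in step 5.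

Step 4
Reactants: 7 diethyl 2,3-dihydroxy-5-methylterephthalate
Product: 8 2,3-dihydroxy-5-methylterephthalic acid
Conditions: NaOH (6 equiv), degassed H2O–EtOH, reflux, N2; then aq HCl, 0 °C
Reagents that add atoms: sodium hydroxide, [Na+].[OH-]
Why: Saponification by acyl–oxygen cleavage; the phenols are ionised first, so a clear excess of NaOH and reflux are used to open the ester shielded by the neighbouring OH and CH3, and oxygen is excluded because the catecholate is easily air-oxidised. Acidification should precipitate 8.

Step 5
Reactants: 8 2,3-dihydroxy-5-methylterephthalic acid
Product: 11 3,4,6-tribromo-5-methylbenzene-1,2-diol, via ring-brominated diacid 9 (not isolated), via dibromo monoacid 10 (not isolated)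
Conditions: Br2 (3.1 equiv), AcOH–H2O, 0 °C to 45 °C; aq NaHSO3 work-up
Reagents that add atoms: bromine, BrBr
Why: Electrophilic aromatic substitution at the one ring CH (para to a hydroxyl) to 9, then two ipso-bromodecarboxylations of ortho-hydroxy benzoic acids, the reaction type by which salicylic acid is converted into tribromophenol by bromine water: attack of Br+ at the carboxyl-bearing carbon gives a cyclohexadienone that is a β-keto acid and loses CO2 on rearomatising (9 to 10 to 11, the order being immaterial). The bisulfite work-up destroys surplus Br2 and should return any o-quinone to the catechol.

Compound list

1 | racemic 3-methyladipic acid (3-methylhexanedioic acid) | CC(CCC(O)=O)CC(O)=O | starting material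
2 | racemic diethyl 3-methyladipate (diethyl 3-methylhexanedioate) | CCOC(=O)CC(C)CCC(=O)OCC | intermediate
3 | diethyl oxalate | CCOC(=O)C(=O)OCC | starting material
4 | triethyl 4-methyl-1-oxopentane-1,2,5-tricarboxylate (mono-oxalyl adipate; mixture of diastereomers, present as its sodium enolate in step 2, not isolated) | CCOC(=O)C(=O)C(C(=O)OCC)CC(C)CC(=O)OCC | intermediate
5 | racemic diethyl 2,3-dihydroxy-5-methylcyclohexa-1,3-diene-1,4-dicarboxylate (bis-enol of the 2,3-dioxo diester) | CCOC(=O)C1=C(O)C(O)=C(C(=O)OCC)C(C)C1 | intermediate
6 | diethyl 1-bromo-3-hydroxy-5-methyl-2-oxocyclohex-3-ene-1,4-dicarboxylate (mixture of diastereomers, forms in step 3, not isolated) | CCOC(=O)C1(Br)CC(C)C(C(=O)OCC)=C(O)C1=O | intermediate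
7 | diethyl 2,3-dihydroxy-5-methylterephthalate | CCOC(=O)c1cc(C)c(C(=O)OCC)c(O)c1O | intermediate
8 | 2,3-dihydroxy-5-methylterephthalic acid | Cc1cc(C(=O)O)c(O)c(O)c1C(=O)O | intermediate
9 | 2-bromo-5,6-dihydroxy-3-methylterephthalic acid (forms in step 5, not isolated) | Cc1c(Br)c(C(=O)O)c(O)c(O)c1C(=O)O | intermediate
10 | 2,4-dibromo-5,6-dihydroxy-3-methylbenzoic acid (forms in step 5, not isolated) | Cc1c(Br)c(O)c(O)c(C(=O)O)c1Br | intermediate
11 | 3,4,6-tribromo-5-methylbenzene-1,2-diol | Cc1c(Br)c(O)c(O)c(Br)c1Br | target

Total step count: 5. Longest linear sequence: 5 steps (1 to 2 to 5 to 7 to 8 to 11); 3 is commercial and enters in step 2.

Steps least certain to work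

Step 2 (key step). The intramolecular self-condensation of 2 to a five-membered β-keto ester may compete with the crossed acylation, or the sequence may stall after the first acylation because closure through the α-carbon next to the methyl branch is slower. Both follow from running two reversible Claisen steps under one set of equilibrating conditions. The fallback takes alkoxide out of the ring-forming event while keeping the same two bonds. It sets out from 2, which with LiN(i-Pr)2 (2.2 equiv) and Me3SiCl present in situ in THF at −78 °C should give racemic 1,6-diethoxy-3-methyl-1,6-bis(trimethylsilyloxy)hexa-1,5-diene F1. Treatment of F1 with oxalyl chloride in CH2Cl2 at −78 °C to rt under high dilution relies on the C-acylation of ketene silyl acetals by acid chlorides, first between the two molecules and then within one, the second event being the counterpart of the Dieckmann closure. Aqueous work-up would return to the route at 5.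

Step 5. Surplus halogen in water may oxidise the catechol to the o-quinone and degrade it further, or the second carboxyl–bromine exchange may stall on a ring already deactivated by two bromines. The fallback separates decarboxylation from halogenation. It sets out from 8, which on heating with Cu2O (cat.) in quinoline at about 190 °C under N2 should lose both carboxyl groups by protodecarboxylation to give 4-methylbenzene-1,2-diol F2, the same compound as A11. Br2 (3.0 equiv) in anhydrous AcOH would then fill the three free ring positions of F2 by ordinary electrophilic substitution, with bisulfite work-up, and the route is rejoined at 11.

Step 3. A second bromination at the other enol carbon may carry the material on to the o-quinone oxidation level, or loss of HBr from 6 may be incomplete. The fallback moves the oxidation to a substrate on which every ring bromination is wanted. It sets out from 5, which in refluxing dilute H2SO4 should undergo ester hydrolysis and double decarboxylation of the β-keto acids to racemic 4-methylcyclohexane-1,2-dione F3. Br2 (4 equiv) in AcOH, followed by bisulfite work-up, should then effect halogenative aromatisation of the enolised F3 and exhaustive ring bromination in one flask. The route is rejoined at 11, bypassing 7 and 8.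

Step 4. Hydroxide attack may be slow at the ester carbonyl that is flanked by a phenoxide and a methyl group, leaving a half-ester, and the catecholate may darken by oxidation if air enters. The fallback cleaves the esters at the ethyl carbon instead of the carbonyl and avoids base. It sets out from 7, which with Me3SiCl and NaI (Me3SiI formed in situ) in MeCN at reflux should undergo dealkylative ester cleavage. Aqueous work-up hydrolyses the silyl esters and silyl ethers and returns to the route at 8. This fallback, F0, makes no compound that the compound list lacks.

## Further compounds

F1 | step 2 | racemic 1,6-diethoxy-3-methyl-1,6-bis(trimethylsilyloxy)hexa-1,5-diene (mixture of double-bond isomers) | CCOC(O[Si](C)(C)C)=CC(C)CC=C(OCC)O[Si](C)(C)C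
F2 | step 5 | 4-methylbenzene-1,2-diol | Cc1ccc(O)c(O)c1
F3 | step 3 | racemic 4-methylcyclohexane-1,2-dione | CC1CCC(=O)C(=O)C1
F0 | step 4 | none | none
A1 | alternative 1 | 4-bromo-1,2-dimethoxybenzene | COc1ccc(Br)cc1OC
A2 | alternative 1 | 3,4-dimethoxybenzyne (1,2-dimethoxy-3,4-didehydrobenzene) | COC1=C(OC)C#CC=C1
A3 | alternative 1 | 3-bromo-1,2-dimethoxy-4-methylbenzene | COc1ccc(C)c(Br)c1OC
A4 | alternative 1 | 1,2,4-tribromo-5,6-dimethoxy-3-methylbenzene | COc1c(Br)c(Br)c(C)c(Br)c1OC
A5 | alternative 2 | 2-hydroxy-3-methylcyclopent-2-en-1-one (cyclotene) | CC1=C(O)C(=O)CC1
A6 | alternative 2 | 2-methoxy-3-methylcyclopent-2-en-1-one | COC1=C(C)CCC1=O
A7 | alternative 2 | 5-methoxy-4-methylcyclopenta-1,4-dien-1-yl pivalate | COC1=C(C)CC=C1OC(=O)C(C)(C)C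
A8 | alternative 2 | 3-bromo-2-methoxy-4-methylphenyl pivalate | COc1c(Br)c(C)ccc1OC(=O)C(C)(C)C
A9 | alternative 3 | racemic dimethyl 3-methyladipate | COC(=O)CC(C)CCC(=O)OC
A10 | alternative 3 | racemic 4-methyl-1,2-bis(trimethylsilyloxy)cyclohex-1-ene | CC1CCC(O[Si](C)(C)C)=C(O[Si](C)(C)C)C1
A11 | alternative 3 | 4-methylbenzene-1,2-diol | Cc1ccc(O)c(O)c1
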